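## Retrosynthetic overview

1. The acrylic acid is unveiled last (acetal → CH2CHO → α-methylenation → Pinnick oxidation); the C3 ester comes from a Yamaguchi acylation with a TBS-protected Roche acid (fragment D).
2. The all-cis C3/C4/C5 array is set on the ring by two bulky-hydride reductions (C5 ketone, then C3 ketone after a site-selective oxidation), with the C4 and C6 side chains cis-diequatorial.
3. The only ring, the cyclohexane, is closed by an intramolecular aldol addition (C3–C4 bond) of an acyclic δ-keto aldehyde.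
4. The keto aldehyde comes from Pd-catalysed acylation of an acetal-bearing alkylzinc (fragment C) with the acid chloride of a Claisen acid.
5. The Claisen acid (quaternary C1 with methyl and vinyl, adjacent C6 centre) comes from an enantioselective Ireland–Claisen rearrangement of the ester of an itaconate-derived acid (fragment B) with an (E)-allylic alcohol (fragment A).

Conventions: ring positions are C1 = C(CH3)(vinyl), C2 = CH2, C3 = C–O(acyl), C4 = carbon bearing the acrylic acid, C5 = C–OH, C6 = carbon bearing the hydroxypropenyl group. "Top" is the ring face of the C1 methyl; in the target the C3, C4, C5 and C6 substituents are all on top and the vinyl is on the bottom.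

Assumption: the (R,R)-bromoborane controller is taken to give the Claisen acid in the absolute sense drawn; if the facial sense proves opposite, its (S,S)-enantiomer is used with no other change.

## Route

### Fragment A (allylic alcohol)

Step 1
Reactants: 1 4-hydroxybutan-2-one
Product: 2 4-(triethylsilyloxy)butan-2-one
Conditions: Et3SiCl, imidazole, CH2Cl2, 0 °C
Reagents that add atoms: chlorotriethylsilane, CC[Si](Cl)(CC)CC
Why: O-silylation masks the primary alcohol as a TES ether that can later be oxidised directly to the aldehyde; no stereocentre is involved.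

Step 2
Reactants: 2 4-(triethylsilyloxy)butan-2-one; 3 triethyl phosphonoacetate
Product: 4 ethyl (2E)-3-methyl-5-(triethylsilyloxy)pent-2-enoate
Conditions: NaH, THF, 0 °C to rt; minor Z isomer removed by chromatography
Reagents that add atoms: none
Why: Horner–Wadsworth–Emmons olefination of the methyl ketone gives mainly the E trisubstituted enoate (ester trans to the CH2CH2O chain), the geometry the later sigmatropic step needs.

Step 3
Reactants: 4 ethyl (2E)-3-methyl-5-(triethylsilyloxy)pent-2-enoate
Product: 5 (2E)-3-methyl-5-(triethylsilyloxy)pent-2-en-1-ol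
Conditions: i-Bu2AlH (2.2 equiv), CH2Cl2, −78 °C; aqueous potassium sodium tartrate
Reagents that add atoms: none
Why: 1,2-reduction of the conjugated ester with i-Bu2AlH gives the allylic alcohol with the alkene geometry retained.

### Fragment B (acid for the Claisen ester)

Step 4
Reactants: 6 monomethyl itaconate (4-methoxy-2-methylidene-4-oxobutanoic acid)
Product: 8 methyl 3-(hydroxymethyl)but-3-enoate, via mixed carbonic anhydride 7 (not isolated)
Conditions: i-BuOCOCl, N-methylmorpholine, THF, −15 °C; then NaBH4, THF/H2O, 0 °C; product silylated promptly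
Reagents that add atoms: none
Why: activation of the free acid as a mixed anhydride followed by borohydride reduction reduces it chemoselectively to the allylic alcohol, leaving the methyl ester and the alkene.

Step 5
Reactants: 8 methyl 3-(hydroxymethyl)but-3-enoate
Product: 9 methyl 3-[(tert-butyldimethylsilyloxy)methyl]but-3-enoate
Conditions: t-BuMe2SiCl, imidazole, DMF, rt
Reagents that add atoms: tert-butylchlorodimethylsilane, CC(C)(C)[Si](C)(C)Cl
Why: O-silylation protects the allylic alcohol (and prevents lactonisation) as a TBS ether that survives until the final acid treatment.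

Step 6
Reactants: 9 methyl 3-[(tert-butyldimethylsilyloxy)methyl]but-3-enoate
Product: 10 3-[(tert-butyldimethylsilyloxy)methyl]but-3-enoic acid
Conditions: LiOH·H2O, THF/H2O, 0 °C; then 1 M HCl to pH 4 at 0 °C
Reagents that add atoms: lithium hydroxide, [Li+].[OH-]
Why: saponification at low temperature gives the acid while keeping the β,γ-alkene out of conjugation.

### Fragment C (alkylzinc)

Step 7
Reactants: 11 acrolein; 12 ethane-1,2-diol
Product: 14 2-(2-bromoethyl)-1,3-dioxolane, via 3-bromopropanal 13 (not isolated)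
Conditions: HBr (g), CH2Cl2, 0 °C; then 12, TsOH (cat.), rt
Reagents that add atoms: hydrogen bromide, Br
Why: conjugate hydrobromination of the enal followed by acid-catalysed acetalisation gives the protected 3-bromopropanal.

Step 8
Reactants: 14 2-(2-bromoethyl)-1,3-dioxolane
Product: 15 2-(2-iodoethyl)-1,3-dioxolane
Conditions: NaI, acetone, reflux
Reagents that add atoms: sodium iodide, [Na+].[I-]
Why: Finkelstein halide exchange gives the iodide needed for mild direct zinc insertion.

Step 9
Reactants: 15 2-(2-iodoethyl)-1,3-dioxolane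
Product: 16 [2-(1,3-dioxolan-2-yl)ethyl]zinc iodide
Conditions: Zn dust (activated with BrCH2CH2Br and Me3SiCl), LiCl, THF, 40 °C
Reagents that add atoms: zinc, [Zn]
Why: oxidative insertion of zinc into the C–I bond gives a non-basic alkylzinc that tolerates the acetal and later acylates without enolising its partner.

### Fragment D (acyl side chain)

Step 10
Reactants: 17 methyl (2R)-3-hydroxy-2-methylpropanoate
Product: 18 methyl (2R)-3-(tert-butyldimethylsilyloxy)-2-methylpropanoate
Conditions: t-BuMe2SiCl, imidazole, CH2Cl2, rt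
Reagents that add atoms: tert-butylchlorodimethylsilane, CC(C)(C)[Si](C)(C)Cl
Why: O-silylation protects the primary alcohol; the stereocentre comes from the chiral pool and is untouched.

Step 11
Reactants: 18 methyl (2R)-3-(tert-butyldimethylsilyloxy)-2-methylpropanoate
Product: 19 (2R)-3-(tert-butyldimethylsilyloxy)-2-methylpropanoic acid
Conditions: LiOH·H2O, THF/MeOH/H2O, 0 °C to rt; then 1 M HCl to pH 4
Reagents that add atoms: lithium hydroxide, [Li+].[OH-]
Why: mild saponification gives the acid without epimerising the α-stereocentre.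

### Main line

Step 12
Reactants: 10 3-[(tert-butyldimethylsilyloxy)methyl]but-3-enoic acid; 5 (2E)-3-methyl-5-(triethylsilyloxy)pent-2-en-1-ol
Product: 20 (2E)-3-methyl-5-(triethylsilyloxy)pent-2-en-1-yl 3-[(tert-butyldimethylsilyloxy)methyl]but-3-enoate
Conditions: DCC, DMAP (5 mol %), CH2Cl2, −20 to 0 °C
Reagents that add atoms: none
Why: Steglich esterification joins fragments A and B; low temperature and little DMAP keep the β,γ-unsaturated acyl unit from isomerising into conjugation.

Step 13
Reactants: 20 (2E)-3-methyl-5-(triethylsilyloxy)pent-2-en-1-yl 3-[(tert-butyldimethylsilyloxy)methyl]but-3-enoate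
Product: 23 (2R,3S)-2-[3-(tert-butyldimethylsilyloxy)prop-1-en-2-yl]-3-ethenyl-3-methyl-5-(triethylsilyloxy)pentanoic acid, via boron ketene acetal 21 (not isolated), via acyloxyborane 22 (not isolated)
Conditions: (4R,5R)-2-bromo-4,5-diphenyl-1,3-bis(4-methylphenylsulfonyl)-1,3,2-diazaborolidine (1.3 equiv), Et3N, toluene/hexane, −78 °C; then −20 °C, 3–5 d; aqueous work-up
Reagents that add atoms: none
Why: enantioselective Ireland–Claisen rearrangement through a chair transition state, in which the ketene acetal with its side chain cis to the allyloxy oxygen and the E-alkene fix the C6/C1 relationship (side chain and methyl cis in the later ring, vinyl trans) and the C2-symmetric sulfonamide ligand on boron selects the face and hence the absolute configuration.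

Step 14
Reactants: 23 (2R,3S)-Claisen acid; 16 [2-(1,3-dioxolan-2-yl)ethyl]zinc iodide
Product: 25 (4R,5S)-4-[3-(tert-butyldimethylsilyloxy)prop-1-en-2-yl]-1-(1,3-dioxolan-2-yl)-5-ethenyl-5-methyl-7-(triethylsilyloxy)heptan-3-one, via acid chloride 24 (not isolated)
Conditions: Me2C=C(Cl)NMe2 (1.2 equiv), CH2Cl2, 0 °C to rt; concentrate; then 16 (1.5 equiv), Pd(PPh3)4 (5 mol %), THF, 0 °C to rt
Reagents that add atoms: none
Why: neutral acid chloride formation and Negishi-type Pd-catalysed acylation of the alkylzinc give the ketone without a basic reagent, so the doubly activated C6–H is neither epimerised nor moved into conjugation.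

Step 15
Reactants: 25 (4R,5S)-ketone
Product: 26 (3S,4R)-4-[3-(tert-butyldimethylsilyloxy)prop-1-en-2-yl]-7-(1,3-dioxolan-2-yl)-3-ethenyl-3-methyl-5-oxoheptanal
Conditions: (COCl)2, DMSO, CH2Cl2, −78 to −35 °C; then Et3N, −78 to 0 °C
Reagents that add atoms: none
Why: under Swern conditions the chlorosulfonium reagent cleaves the primary TES ether and oxidises it to the aldehyde in one operation, while the TBS ether, acetal and ketone are untouched.

Step 16
Reactants: 26 (3S,4R)-keto aldehyde
Product: 27 ring ketol (C5 ketone; C3-OH bottom; C4 (1,3-dioxolan-2-yl)methyl top; C6 3-(tert-butyldimethylsilyloxy)prop-1-en-2-yl top; C1 methyl top; C1 vinyl bottom)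
Conditions: proline (30 mol %, the enantiomer matched to 26), DMSO, rt (high dilution)
Reagents that add atoms: none
Why: intramolecular aldol addition (6-enolendo-exo-trig) through the enamine at the unhindered C4 methylene, the only enol position that reaches the aldehyde through a six-membered ring, closes the cyclohexane; C4 settles equatorial, cis to the C6 side chain, and the C3 carbinol (mainly equatorial, bottom face; any epimer is carried along) is reset in steps 18 and 19.

Step 17
Reactants: 27 ring ketol
Product: 28 ring diol (C3-OH bottom; C5-OH top; other substituents as in 27)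
Conditions: LiBH(s-Bu)3 (2.5 equiv), THF, −78 °C; then NaOH, H2O2
Reagents that add atoms: none
Why: bulky-hydride ketone reduction on the chair with both α-substituents equatorial and the C1 methyl axial on top, so hydride attacks C5 equatorially from the bottom face and the new alcohol is axial on top, cis to both neighbours.

Step 18
Reactants: 28 ring diol
Product: 29 ring hydroxy ketone (C3 ketone; C5-OH top)
Conditions: TEMPO (20 mol %), PhI(OAc)2 (1.2 equiv), CH2Cl2, 0 °C to rt
Reagents that add atoms: none
Why: nitroxyl-catalysed (oxoammonium) oxidation is sterically selective for the unhindered equatorial C3 alcohol over the axial C5 alcohol, which is flanked by two branched carbons and 1,3-diaxial to the C1 methyl; C4 stays equatorial next to the new ketone.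

Step 19
Reactants: 29 ring hydroxy ketone
Product: 30 ring syn-diol (C3-OH top; C5-OH top)
Conditions: LiBH(s-Bu)3 (2.5 equiv), THF, −78 °C; then NaOH, H2O2
Reagents that add atoms: none
Why: second bulky-hydride reduction, in which the top face of the C3 ketone is screened by the syn-axial C1 methyl and C5 oxygen, so hydride enters from the bottom and the new C3 alcohol is axial on top, completing the all-cis C3/C4/C5/C6 array.

Step 20
Reactants: 30 ring syn-diol; 19 (2R)-3-(tert-butyldimethylsilyloxy)-2-methylpropanoic acid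
Product: 32 C3 ester of 30 with the (2R)-3-(tert-butyldimethylsilyloxy)-2-methylpropanoyl group (C5-OH free), via mixed anhydride 31 (not isolated)
Conditions: 19 (1.1 equiv), 2,4,6-Cl3C6H2COCl, Et3N, toluene, rt; then 30, DMAP, toluene, 0 °C to rt
Reagents that add atoms: none
Why: Yamaguchi esterification acylates the C3 alcohol (one branched neighbour) in preference to the doubly flanked C5 alcohol, and the α-stereocentre of the acid is retained.

Step 21
Reactants: 32 C3 ester
Product: 33 triol aldehyde (C4 CH2CHO; C5-OH and both primary alcohols free; rests largely as the C5 lactol)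
Conditions: 1 M HCl, THF, rt
Reagents that add atoms: water, O
Why: acid-catalysed acetal hydrolysis and desilylation remove the dioxolane and both TBS ethers in one operation while the ester survives, and the freed aldehyde is buffered as the five-membered lactol with the cis C5 hydroxyl.

Step 22
Reactants: 33 triol aldehyde
Product: 34 enal (C4 C(=CH2)CHO)
Conditions: aq. CH2O (37 %), pyrrolidine (20 mol %), EtCO2H (20 mol %), i-PrOH, 45 °C
Reagents that add atoms: formaldehyde, C=O
Why: organocatalytic Mannich-type α-methylenation (enamine addition to formaldehyde, then amine elimination) turns the CH2CHO unit into the 2-substituted acrolein without touching a stereocentre.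

Step 23
Reactants: 34 enal
Product: 35 2-[(1S,2S,3R,4S,6R)-4-ethenyl-2-hydroxy-3-(3-hydroxyprop-1-en-2-yl)-6-{[(2R)-3-hydroxy-2-methylpropanoyl]oxy}-4-methylcyclohexyl]prop-2-enoic acid (target)
Conditions: NaClO2, NaH2PO4, 2-methylbut-2-ene, t-BuOH/H2O, 0 °C; extraction at pH 4–5
Reagents that add atoms: sodium chlorite, [Na+].[O-]Cl=O
Why: Pinnick oxidation converts the enal to the acrylic acid chemoselectively in the presence of free alcohols and alkenes (the alkene scavenger removes HOCl), and the buffered cold work-up avoids lactonisation onto the C5 hydroxyl.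

## Compound list

1 | 4-hydroxybutan-2-one | CC(=O)CCO | starting material
2 | 4-(triethylsilyloxy)butan-2-one | CC(=O)CCO[Si](CC)(CC)CC | intermediate
3 | triethyl phosphonoacetate | CCOC(=O)CP(=O)(OCC)OCC | starting material
4 | ethyl (2E)-3-methyl-5-(triethylsilyloxy)pent-2-enoate | CCOC(=O)/C=C(C)/CCO[Si](CC)(CC)CC | intermediate
5 | (2E)-3-methyl-5-(triethylsilyloxy)pent-2-en-1-ol | OC/C=C(C)/CCO[Si](CC)(CC)CC | intermediate
6 | monomethyl itaconate (4-methoxy-2-methylidene-4-oxobutanoic acid) | C=C(CC(=O)OC)C(=O)O | starting material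
7 | mixed carbonic anhydride of 6 with isobutyl carbonate | C=C(CC(=O)OC)C(=O)OC(=O)OCC(C)C | intermediate
8 | methyl 3-(hydroxymethyl)but-3-enoate | C=C(CO)CC(=O)OC | intermediate
9 | methyl 3-[(tert-butyldimethylsilyloxy)methyl]but-3-enoate | C=C(CO[Si](C)(C)C(C)(C)C)CC(=O)OC | intermediate
10 | 3-[(tert-butyldimethylsilyloxy)methyl]but-3-enoic acid | C=C(CO[Si](C)(C)C(C)(C)C)CC(=O)O | intermediate
11 | acrolein (prop-2-enal) | C=CC=O | starting material
12 | ethane-1,2-diol | OCCO | starting material
13 | 3-bromopropanal | BrCCC=O | intermediate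
14 | 2-(2-bromoethyl)-1,3-dioxolane | BrCCC1OCCO1 | intermediate
15 | 2-(2-iodoethyl)-1,3-dioxolane | ICCC1OCCO1 | intermediate
16 | [2-(1,3-dioxolan-2-yl)ethyl]zinc iodide | I[Zn]CCC1OCCO1 | intermediate
17 | methyl (2R)-3-hydroxy-2-methylpropanoate (Roche ester) | COC(=O)[C@H](C)CO | starting material
18 | methyl (2R)-3-(tert-butyldimethylsilyloxy)-2-methylpropanoate | COC(=O)[C@H](C)CO[Si](C)(C)C(C)(C)C | intermediate
19 | (2R)-3-(tert-butyldimethylsilyloxy)-2-methylpropanoic acid | OC(=O)[C@H](C)CO[Si](C)(C)C(C)(C)C | intermediate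
20 | (2E)-3-methyl-5-(triethylsilyloxy)pent-2-en-1-yl 3-[(tert-butyldimethylsilyloxy)methyl]but-3-enoate | C=C(CO[Si](C)(C)C(C)(C)C)CC(=O)OC/C=C(C)/CCO[Si](CC)(CC)CC | intermediate
21 | boron ketene acetal of 20 (side chain cis to the allyloxy oxygen; boron carries the (R,R)-ditosyl-diphenylethylenediamine ligand) | C=C(CO[Si](C)(C)C(C)(C)C)/C=C(\OC/C=C(C)/CCO[Si](CC)(CC)CC)OB1N(S(=O)(=O)c2ccc(C)cc2)[C@H](c2ccccc2)[C@@H](c2ccccc2)N1S(=O)(=O)c1ccc(C)cc1 | intermediate
22 | acyloxyborane (boron carboxylate of 23) | C=C[C@](C)(CCO[Si](CC)(CC)CC)[C@@H](C(=O)OB1N(S(=O)(=O)c2ccc(C)cc2)[C@H](c2ccccc2)[C@@H](c2ccccc2)N1S(=O)(=O)c1ccc(C)cc1)C(=C)CO[Si](C)(C)C(C)(C)C | intermediate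
23 | (2R,3S)-2-[3-(tert-butyldimethylsilyloxy)prop-1-en-2-yl]-3-ethenyl-3-methyl-5-(triethylsilyloxy)pentanoic acid | C=C[C@](C)(CCO[Si](CC)(CC)CC)[C@@H](C(=O)O)C(=C)CO[Si](C)(C)C(C)(C)C | intermediate
24 | acid chloride of 23 | C=C[C@](C)(CCO[Si](CC)(CC)CC)[C@@H](C(=O)Cl)C(=C)CO[Si](C)(C)C(C)(C)C | intermediate
25 | (4R,5S)-4-[3-(tert-butyldimethylsilyloxy)prop-1-en-2-yl]-1-(1,3-dioxolan-2-yl)-5-ethenyl-5-methyl-7-(triethylsilyloxy)heptan-3-one | C=C[C@](C)(CCO[Si](CC)(CC)CC)[C@@H](C(=O)CCC1OCCO1)C(=C)CO[Si](C)(C)C(C)(C)C | intermediate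
26 | (3S,4R)-4-[3-(tert-butyldimethylsilyloxy)prop-1-en-2-yl]-7-(1,3-dioxolan-2-yl)-3-ethenyl-3-methyl-5-oxoheptanal | C=C[C@](C)(CC=O)[C@@H](C(=O)CCC1OCCO1)C(=C)CO[Si](C)(C)C(C)(C)C | intermediate
27 | ring ketol: C5 ketone, C3-OH bottom, C4 (1,3-dioxolan-2-yl)methyl top, C6 3-(tert-butyldimethylsilyloxy)prop-1-en-2-yl top, C1 methyl top, C1 vinyl bottom | C=C[C@]1(C)C[C@H](O)[C@@H](CC2OCCO2)C(=O)[C@H]1C(=C)CO[Si](C)(C)C(C)(C)C | intermediate
28 | ring diol: as 27 with C5-OH top (C3-OH bottom) | C=C[C@]1(C)C[C@H](O)[C@@H](CC2OCCO2)[C@@H](O)[C@H]1C(=C)CO[Si](C)(C)C(C)(C)C | intermediate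
29 | ring hydroxy ketone: C3 ketone, C5-OH top, side chains as in 27 | C=C[C@]1(C)CC(=O)[C@@H](CC2OCCO2)[C@@H](O)[C@H]1C(=C)CO[Si](C)(C)C(C)(C)C | intermediate
30 | ring syn-diol: C3-OH top, C5-OH top, side chains as in 27 | C=C[C@]1(C)C[C@@H](O)[C@@H](CC2OCCO2)[C@@H](O)[C@H]1C(=C)CO[Si](C)(C)C(C)(C)C | intermediate
31 | mixed anhydride of 19 with 2,4,6-trichlorobenzoic acid | O=C(OC(=O)c1c(Cl)cc(Cl)cc1Cl)[C@H](C)CO[Si](C)(C)C(C)(C)C | intermediate
32 | C3 (2R)-3-(tert-butyldimethylsilyloxy)-2-methylpropanoate of 30 (C5-OH free) | C=C[C@]1(C)C[C@@H](OC(=O)[C@H](C)CO[Si](C)(C)C(C)(C)C)[C@@H](CC2OCCO2)[C@@H](O)[C@H]1C(=C)CO[Si](C)(C)C(C)(C)C | intermediate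
33 | triol aldehyde: C4 2-oxoethyl, C3 (2R)-3-hydroxy-2-methylpropanoate, C5-OH, C6 3-hydroxyprop-1-en-2-yl (open form of the lactol) | C=C[C@]1(C)C[C@@H](OC(=O)[C@H](C)CO)[C@@H](CC=O)[C@@H](O)[C@H]1C(=C)CO | intermediate
34 | enal: as 33 with C4 3-oxoprop-1-en-2-yl | C=C[C@]1(C)C[C@@H](OC(=O)[C@H](C)CO)[C@@H](C(=C)C=O)[C@@H](O)[C@H]1C(=C)CO | intermediate
35 | 2-[(1S,2S,3R,4S,6R)-4-ethenyl-2-hydroxy-3-(3-hydroxyprop-1-en-2-yl)-6-{[(2R)-3-hydroxy-2-methylpropanoyl]oxy}-4-methylcyclohexyl]prop-2-enoic acid | C=C[C@]1(C)C[C@@H](OC(=O)[C@H](C)CO)[C@@H](C(=C)C(=O)O)[C@@H](O)[C@H]1C(=C)CO | target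

## Step count and risks

Total step count: 23.
Longest linear sequence: 15 steps (steps 1–3, then 12–23; the branch through steps 4–6 is equally long).

Steps most likely to fail, each with a fallback:

Step 13 (enantioselective Ireland–Claisen). The β,γ-unsaturated ester may enolise with poor geometry control or give low enantioselectivity. The fallback sets out from ester 20 and returns at acid 23. LiN(i-Pr)2 in THF at −78 °C followed by Me3SiCl/Et3N gives the trimethylsilyl ketene acetal F1 (side chain cis to the allyloxy oxygen). On warming to rt it rearranges through the same chair to the racemic trimethylsilyl ester F2, and aqueous work-up gives the racemic acid F3 with the same relative configuration. Crystallisation with 1-phenylethylamine gives the single diastereomeric ammonium salt F4 (the amine enantiomer is chosen by which salt crystallises), and acidification releases 23.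

Step 16 (aldol ring closure). Enamine formation at the hindered ketone may be slow, and C6 may epimerise or the alkene drift into conjugation. The fallback sets out from ketone 25 and returns at ketol 27; it generates the C4 enolate regiospecifically under non-equilibrating conditions. LiN(i-Pr)2 and Me3SiCl in THF at −78 °C give the kinetic trimethylsilyl enol ether F5, and N-bromosuccinimide at −78 °C gives the α-bromo ketone F6 (both C4 epimers). Swern oxidation as in step 15 then gives the α-bromo keto aldehyde F7. SmI2 in THF at −78 °C forms the samarium enolate at C4 only, which closes the ring by an intramolecular Reformatsky-type aldol addition to give 27.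

Step 18 (site-selective oxidation). The oxidant may not distinguish the two secondary alcohols cleanly. The fallback sets out from diol 28 and returns at triol aldehyde 33; it replaces reagent selectivity by protecting-group differentiation and also removes the site selection in step 20. Et3SiOTf/2,6-lutidine gives the bis(triethylsilyl) ether F8, and PPTS in MeOH/CH2Cl2 at 0 °C removes only the unhindered equatorial C3 silyl group to give the C3 alcohol F9. Dess–Martin periodinane gives the C3 ketone F10, and LiBH(s-Bu)3 at −78 °C gives the top-face C3 alcohol F11. Yamaguchi acylation with 19 (through 31) gives the ester F12, and the conditions of step 21 remove the triethylsilyl group together with the TBS ethers and the acetal to give 33.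

Further compounds

F1 | step 13 | trimethylsilyl ketene acetal of 20 (side chain cis to the allyloxy oxygen) | C=C(CO[Si](C)(C)C(C)(C)C)/C=C(\OC/C=C(C)/CCO[Si](CC)(CC)CC)O[Si](C)(C)C
F2 | step 13 | racemic trimethylsilyl ester of the Claisen acid (both enantiomers) | C=C[C@](C)(CCO[Si](CC)(CC)CC)[C@@H](C(=O)O[Si](C)(C)C)C(=C)CO[Si](C)(C)C(C)(C)C.C=C[C@@](C)(CCO[Si](CC)(CC)CC)[C@H](C(=O)O[Si](C)(C)C)C(=C)CO[Si](C)(C)C(C)(C)C
F3 | step 13 | racemic (2R*,3S*)-Claisen acid (both enantiomers) | C=C[C@](C)(CCO[Si](CC)(CC)CC)[C@@H](C(=O)O)C(=C)CO[Si](C)(C)C(C)(C)C.C=C[C@@](C)(CCO[Si](CC)(CC)CC)[C@H](C(=O)O)C(=C)CO[Si](C)(C)C(C)(C)C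
F4 | step 13 | 1-phenylethylammonium salt of 23 (one amine enantiomer, drawn without its configuration) | C=C[C@](C)(CCO[Si](CC)(CC)CC)[C@@H](C(=O)[O-])C(=C)CO[Si](C)(C)C(C)(C)C.CC([NH3+])c1ccccc1
F5 | step 16 | kinetic (Z)-trimethylsilyl enol ether of 25 (C4=C5) | C=C[C@](C)(CCO[Si](CC)(CC)CC)[C@@H](/C(O[Si](C)(C)C)=C/CC1OCCO1)C(=C)CO[Si](C)(C)C(C)(C)C
F6 | step 16 | C4-bromo ketone from 25 (both C4 epimers) | C=C[C@](C)(CCO[Si](CC)(CC)CC)[C@@H](C(=O)C(Br)CC1OCCO1)C(=C)CO[Si](C)(C)C(C)(C)C
F7 | step 16 | C4-bromo keto aldehyde (both C4 epimers) | C=C[C@](C)(CC=O)[C@@H](C(=O)C(Br)CC1OCCO1)C(=C)CO[Si](C)(C)C(C)(C)C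
F8 | step 18 | C3,C5-bis(triethylsilyl) ether of 28 | C=C[C@]1(C)C[C@H](O[Si](CC)(CC)CC)[C@@H](CC2OCCO2)[C@@H](O[Si](CC)(CC)CC)[C@H]1C(=C)CO[Si](C)(C)C(C)(C)C
F9 | step 18 | C5 triethylsilyl ether with free bottom-face C3 alcohol | C=C[C@]1(C)C[C@H](O)[C@@H](CC2OCCO2)[C@@H](O[Si](CC)(CC)CC)[C@H]1C(=C)CO[Si](C)(C)C(C)(C)C
F10 | step 18 | C3 ketone with C5 triethylsilyl ether | C=C[C@]1(C)CC(=O)[C@@H](CC2OCCO2)[C@@H](O[Si](CC)(CC)CC)[C@H]1C(=C)CO[Si](C)(C)C(C)(C)C
F11 | step 18 | top-face C3 alcohol with C5 triethylsilyl ether | C=C[C@]1(C)C[C@@H](O)[C@@H](CC2OCCO2)[C@@H](O[Si](CC)(CC)CC)[C@H]1C(=C)CO[Si](C)(C)C(C)(C)C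
F12 | step 18 | C3 (2R)-3-(tert-butyldimethylsilyloxy)-2-methylpropanoate with C5 triethylsilyl ether | C=C[C@]1(C)C[C@@H](OC(=O)[C@H](C)CO[Si](C)(C)C(C)(C)C)[C@@H](CC2OCCO2)[C@@H](O[Si](CC)(CC)CC)[C@H]1C(=C)CO[Si](C)(C)C(C)(C)C
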